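**Retrosynthetic overview**
1. The target comes from its penta-silyl ether by global desilylation; the five phenols travel as TBS ethers throughout.
2. The protected bicycle comes in one operation from an acyclic α-bromo tert-butyl ester: radical closure of the C3a–C6a bond (tetrahydrofuran ring, 5-exo), then capture of the benzylic cation at C3 by the ester oxygen (O2–C3, lactone ring).
3. Enabling feature: C6a is α to the lactone carbonyl C1 (radical site), and C3a–C3 is a latent electron-rich styrene whose benzylic carbon C3 ends up carrying lactone oxygen O2. Ether oxygen O5 ties C6 to C4 as a three-atom tether, so the radical–styrene union is a 5-exo closure steered by the single stereocentre C6.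
4. The bromo ester comes from α-bromination of the cinnamyl ether ester, which comes from cross-metathesis of an O-allyl (S)-β-hydroxy ester with a silylated styrene; the (S)-alcohol comes from asymmetric transfer hydrogenation of an aryl β-keto ester.
5. Ring order: tetrahydrofuran ring first (C–C bond), lactone ring second (C–O bond), both in the same step.

Key step: step 9

Remark: ring atoms are numbered as in furo[3,4-c]furan-1-one (C1 carbonyl, O2, C3, C3a, C4, O5, C6, C6a); TBS = tert-butyldimethylsilyl, TBSO = tert-butyldimethylsilyloxy. The sense of induction in step 3 is assigned by analogy with aryl ketones and is to be confirmed before the material is carried on.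

**Step 1**
Reactants: 1 methyl 3,4-dihydroxybenzoate
Product: 2 methyl 3,4-bis(TBSO)benzoate
Conditions: TBSCl (2.4 equiv), imidazole (5 equiv), DMF, rt
Reagents that add atoms: tert-butyldimethylsilyl chloride, CC(C)(C)[Si](C)(C)Cl
Why: Imidazole-promoted silylation of phenols (standard silyl ether protection) leaves the methyl ester untouched and installs ethers that survive strong base at low temperature, ruthenium carbenes and radical conditions, yet fall to buffered fluoride at the end without stress on the two benzylic C–O bonds.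

**Step 2**
Reactants: 2 methyl 3,4-bis(TBSO)benzoate
Product: 3 tert-butyl 3-[3,4-bis(TBSO)phenyl]-3-oxopropanoate
Conditions: tert-butyl acetate (2.4 equiv), LiN(i-Pr)2 (2.5 equiv), THF, −78 °C; then 2, −78 → 0 °C; aq NH4Cl
Reagents that add atoms: tert-butyl acetate, CC(=O)OC(C)(C)C
Why: Crossed Claisen condensation of a non-enolisable benzoate with the preformed lithium enolate of tert-butyl acetate, used in excess because the product is deprotonated as it forms, which also protects the ketone from a second addition.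

**Step 3**
Reactants: 3 tert-butyl 3-[3,4-bis(TBSO)phenyl]-3-oxopropanoate
Product: 4 tert-butyl (3S)-3-[3,4-bis(TBSO)phenyl]-3-hydroxypropanoate
Conditions: RuCl[(S,S)-TsDPEN](p-cymene) (1 mol %), HCO2H/Et3N (5:2), CH2Cl2, 30 °C
Reagents that add atoms: none
Why: Noyori–Ikariya asymmetric transfer hydrogenation of an aryl β-keto ester; the new stereocentre (later C6) is set by the catalyst, the (S,S)-ligand delivering hydride to the ketone face that should give the (S)-benzylic alcohol by analogy with simple aryl ketones, to be confirmed by Mosher ester analysis.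

**Step 4**
Reactants: 4 tert-butyl (3S)-3-[3,4-bis(TBSO)phenyl]-3-hydroxypropanoate
Product: 5 tert-butyl (3S)-3-(allyloxy)-3-[3,4-bis(TBSO)phenyl]propanoate
Conditions: allyl bromide (5 equiv), Ag2O (2 equiv), 4 Å molecular sieves, Et2O, rt, dark
Reagents that add atoms: allyl bromide, C=CCBr
Why: Silver oxide-mediated O-alkylation (Purdie-type Williamson etherification) works without a free alkoxide, so the aldol is not exposed to retro-aldol cleavage or β-elimination, and no bond to the stereocentre is broken.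

**Step 5**
Reactants: 6 3,4,5-trihydroxybenzaldehyde
Product: 7 3,4,5-tris(TBSO)benzaldehyde
Conditions: TBSCl (3.6 equiv), imidazole (7 equiv), DMF, rt
Reagents that add atoms: tert-butyldimethylsilyl chloride, CC(C)(C)[Si](C)(C)Cl
Why: Standard imidazole-promoted silylation of phenols as in step 1; the aldehyde is inert under these conditions.

**Step 6**
Reactants: 7 3,4,5-tris(TBSO)benzaldehyde
Product: 8 3,4,5-tris(TBSO)styrene
Conditions: Ph3PCH3Br (1.3 equiv), NaN(SiMe3)2 (1.25 equiv), THF, 0 °C; then 7, 0 °C → rt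
Reagents that add atoms: methyltriphenylphosphonium bromide, C[P+](c1ccccc1)(c1ccccc1)c1ccccc1.[Br-]
Why: Wittig methylenation of a non-enolisable aldehyde with the preformed ylide, so that no excess base is left to attack the aryl silyl ethers.

**Step 7**
Reactants: 5 tert-butyl (3S)-3-(allyloxy)-3-[3,4-bis(TBSO)phenyl]propanoate; 8 3,4,5-tris(TBSO)styrene (2 equiv)
Product: 9 tert-butyl (3S)-3-[3,4-bis(TBSO)phenyl]-3-{[(2E)-3-[3,4,5-tris(TBSO)phenyl]prop-2-en-1-yl]oxy}propanoate
Conditions: second-generation Hoveyda–Grubbs catalyst RuCl2(H2IMes)(=CH-2-(i-PrO)C6H4) (5 mol %), CH2Cl2, 40 °C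
Reagents that add atoms: none
Why: Olefin cross-metathesis of a terminal allyl ether with an electron-rich styrene that homodimerises only slowly and is used in excess; the conjugated (E)-alkene is the thermodynamic product and the stereocentre is remote from the reacting alkene.

**Step 8**
Reactants: 9 tert-butyl (3S)-3-[3,4-bis(TBSO)phenyl]-3-{[(2E)-3-[3,4,5-tris(TBSO)phenyl]prop-2-en-1-yl]oxy}propanoate
Product: 12 tert-butyl (2RS,3R)-2-bromo-3-[3,4-bis(TBSO)phenyl]-3-{[(2E)-3-[3,4,5-tris(TBSO)phenyl]prop-2-en-1-yl]oxy}propanoate, via lithium enolate 10 (not isolated), via trimethylsilyl ketene acetal 11 (not isolated)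
Conditions: LiN(i-Pr)2 (1.2 equiv), Me3SiCl (1.5 equiv, present from the start), THF, −78 °C; then NBS (1.05 equiv), −78 °C; aq NaHCO3
Reagents that add atoms: N-bromosuccinimide, O=C1CCC(=O)N1Br
Why: Kinetic ester deprotonation at −78 °C with internal silyl quench traps the β-alkoxy enolate before it can expel the ether oxygen, and the silyl ketene acetal is brominated by NBS far faster than the styrene (electrophilic α-halogenation of a silyl ketene acetal); the bromine-bearing centre forms as an epimer mixture, harmless because it becomes the radical centre, and C3 is untouched (its descriptor changes from S to R only through the priority change).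

**Step 9**
Reactants: 12 tert-butyl (2RS,3R)-2-bromo-3-[3,4-bis(TBSO)phenyl]-3-{[(2E)-3-[3,4,5-tris(TBSO)phenyl]prop-2-en-1-yl]oxy}propanoate
Product: 16 (3S,3aR,6S,6aS)-6-[3,4-bis(TBSO)phenyl]-3-[3,4,5-tris(TBSO)phenyl]tetrahydro-1H,3H-furo[3,4-c]furan-1-one, via α-ester radical 13 (not isolated), via cyclised benzylic radical 14 (not isolated), via benzylic cation 15 (not isolated)
Conditions: fac-Ir(ppy)3 (1 mol %), 2,6-lutidine (2 equiv), degassed MeCN/CH2Cl2 (1:1, 0.01 M), blue LEDs (450 nm), 25 °C
Reagents that add atoms: none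
Why: The excited trivalent iridium photocatalyst transfers one electron to the C–Br bond of 12, and the electrophilic α-ester radical 13 adds to the inner carbon of the electron-rich cinnamyl double bond, which forms the C3a–C6a bond, closes the tetrahydrofuran ring and gives benzylic radical 14; the tetravalent iridium formed in the first event (or bromine-atom transfer followed by ionisation) oxidises 14 to the para-silyloxy-stabilised cation 15, which is captured by the carbonyl oxygen of the cis tert-butyl ester with loss of isobutene to close the lactone. The closest known reaction type is the photoredox radical–polar crossover (atom-transfer) carbolactonisation of styrenes with α-bromo esters, joined here to the 5-exo cyclisation of β-allyloxy α-bromo esters long used for tetrahydrofuran lignans. The tetrahydrofuran ring closes in the 5-exo-trig mode (6-endo attack would forgo the benzylic radical), and the lactone closes by five-membered collapse of the cation onto the ester carbonyl oxygen, the mode of a halolactonisation of a tert-butyl ester. C6a and C3a are controlled by the existing stereocentre C6 through a chair-like Beckwith–Houk transition state with the C6 aryl group pseudo-equatorial, so that the ester and the styryl arm both end up trans to that aryl group and therefore cis to each other, the only arrangement that can lactonise; the bromine-bearing carbon of 12 is planarised in the radical, so its epimer mixture is of no consequence. C3 is set in the cation capture, the aryl group taking the convex (exo) face trans to C4, which should be both the kinetically preferred approach (allylic 1,3-strain in the cation) and the thermodynamic isomer. The step needs the cation to be trapped by the ester faster than by bromide or by proton loss, which the cis placement of the ester and the hindered base secure, and a low concentration keeps the radical chemistry intramolecular.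

**Step 10**
Reactants: 16 (3S,3aR,6S,6aS)-6-[3,4-bis(TBSO)phenyl]-3-[3,4,5-tris(TBSO)phenyl]tetrahydro-1H,3H-furo[3,4-c]furan-1-one
Product: 17 (3S,3aR,6S,6aS)-6-(3,4-dihydroxyphenyl)-3-(3,4,5-trihydroxyphenyl)tetrahydro-1H,3H-furo[3,4-c]furan-1-one (CNP0290035.1)
Conditions: Bu4NF (6 equiv), AcOH (6 equiv), THF, 0 °C, argon
Reagents that add atoms: none
Why: Fluoride-induced cleavage of the five aryl silyl ethers; acetic acid keeps the liberated phenols protonated, so that no phenoxide can open the lactone or expel the benzylic oxygen at C3 or C6 through a para-quinone methide, and all four stereocentres stay as set.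

**Compound list**
1 | methyl 3,4-dihydroxybenzoate | COC(=O)c1ccc(O)c(O)c1 | starting material
2 | methyl 3,4-bis(TBSO)benzoate | COC(=O)c1ccc(O[Si](C)(C)C(C)(C)C)c(O[Si](C)(C)C(C)(C)C)c1 | intermediate
3 | tert-butyl 3-[3,4-bis(TBSO)phenyl]-3-oxopropanoate | CC(C)(C)OC(=O)CC(=O)c1ccc(O[Si](C)(C)C(C)(C)C)c(O[Si](C)(C)C(C)(C)C)c1 | intermediate
4 | tert-butyl (3S)-3-[3,4-bis(TBSO)phenyl]-3-hydroxypropanoate | O[C@H](c1ccc(O[Si](C)(C)C(C)(C)C)c(O[Si](C)(C)C(C)(C)C)c1)CC(=O)OC(C)(C)C | intermediate
5 | tert-butyl (3S)-3-(allyloxy)-3-[3,4-bis(TBSO)phenyl]propanoate | C=CCO[C@H](c1ccc(O[Si](C)(C)C(C)(C)C)c(O[Si](C)(C)C(C)(C)C)c1)CC(=O)OC(C)(C)C | intermediate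
6 | 3,4,5-trihydroxybenzaldehyde | O=Cc1cc(O)c(O)c(O)c1 | starting material
7 | 3,4,5-tris(TBSO)benzaldehyde | O=Cc1cc(O[Si](C)(C)C(C)(C)C)c(O[Si](C)(C)C(C)(C)C)c(O[Si](C)(C)C(C)(C)C)c1 | intermediate
8 | 3,4,5-tris(TBSO)styrene | C=Cc1cc(O[Si](C)(C)C(C)(C)C)c(O[Si](C)(C)C(C)(C)C)c(O[Si](C)(C)C(C)(C)C)c1 | intermediate
9 | tert-butyl (3S)-3-[3,4-bis(TBSO)phenyl]-3-{[(2E)-3-[3,4,5-tris(TBSO)phenyl]prop-2-en-1-yl]oxy}propanoate | CC(C)(C)OC(=O)C[C@H](OC/C=C/c1cc(O[Si](C)(C)C(C)(C)C)c(O[Si](C)(C)C(C)(C)C)c(O[Si](C)(C)C(C)(C)C)c1)c1ccc(O[Si](C)(C)C(C)(C)C)c(O[Si](C)(C)C(C)(C)C)c1 | intermediate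
10 | lithium enolate of ester 9 (enolate geometry not defined) | CC(C)(C)OC(O[Li])=C[C@H](OC/C=C/c1cc(O[Si](C)(C)C(C)(C)C)c(O[Si](C)(C)C(C)(C)C)c(O[Si](C)(C)C(C)(C)C)c1)c1ccc(O[Si](C)(C)C(C)(C)C)c(O[Si](C)(C)C(C)(C)C)c1 | intermediate (not isolated)
11 | trimethylsilyl ketene acetal of ester 9 (geometry not defined) | CC(C)(C)OC(O[Si](C)(C)C)=C[C@H](OC/C=C/c1cc(O[Si](C)(C)C(C)(C)C)c(O[Si](C)(C)C(C)(C)C)c(O[Si](C)(C)C(C)(C)C)c1)c1ccc(O[Si](C)(C)C(C)(C)C)c(O[Si](C)(C)C(C)(C)C)c1 | intermediate (not isolated)
12 | tert-butyl (2RS,3R)-2-bromo-3-[3,4-bis(TBSO)phenyl]-3-{[(2E)-3-[3,4,5-tris(TBSO)phenyl]prop-2-en-1-yl]oxy}propanoate (epimer mixture at C2) | CC(C)(C)OC(=O)C(Br)[C@H](OC/C=C/c1cc(O[Si](C)(C)C(C)(C)C)c(O[Si](C)(C)C(C)(C)C)c(O[Si](C)(C)C(C)(C)C)c1)c1ccc(O[Si](C)(C)C(C)(C)C)c(O[Si](C)(C)C(C)(C)C)c1 | intermediate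
13 | α-ester radical from 12 (radical at C2, benzylic ether stereocentre as in 12) | CC(C)(C)OC(=O)[CH][C@H](OC/C=C/c1cc(O[Si](C)(C)C(C)(C)C)c(O[Si](C)(C)C(C)(C)C)c(O[Si](C)(C)C(C)(C)C)c1)c1ccc(O[Si](C)(C)C(C)(C)C)c(O[Si](C)(C)C(C)(C)C)c1 | intermediate (not isolated)
14 | cyclised benzylic radical: tert-butyl 2-aryl-4-[aryl(radical)methyl]tetrahydrofuran-3-carboxylate, 2,3-trans-3,4-cis | CC(C)(C)OC(=O)[C@@H]1[C@@H](c2ccc(O[Si](C)(C)C(C)(C)C)c(O[Si](C)(C)C(C)(C)C)c2)OC[C@@H]1[CH]c1cc(O[Si](C)(C)C(C)(C)C)c(O[Si](C)(C)C(C)(C)C)c(O[Si](C)(C)C(C)(C)C)c1 | intermediate (not isolated)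
15 | benzylic cation derived from 14 by one-electron oxidation | CC(C)(C)OC(=O)[C@@H]1[C@@H](c2ccc(O[Si](C)(C)C(C)(C)C)c(O[Si](C)(C)C(C)(C)C)c2)OC[C@@H]1[CH+]c1cc(O[Si](C)(C)C(C)(C)C)c(O[Si](C)(C)C(C)(C)C)c(O[Si](C)(C)C(C)(C)C)c1 | intermediate (not isolated)
16 | (3S,3aR,6S,6aS)-6-[3,4-bis(TBSO)phenyl]-3-[3,4,5-tris(TBSO)phenyl]tetrahydro-1H,3H-furo[3,4-c]furan-1-one (cis ring fusion, both aryl groups exo) | O=C1O[C@H](c2cc(O[Si](C)(C)C(C)(C)C)c(O[Si](C)(C)C(C)(C)C)c(O[Si](C)(C)C(C)(C)C)c2)[C@H]2CO[C@H](c3ccc(O[Si](C)(C)C(C)(C)C)c(O[Si](C)(C)C(C)(C)C)c3)[C@@H]12 | intermediate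
17 | (3S,3aR,6S,6aS)-6-(3,4-dihydroxyphenyl)-3-(3,4,5-trihydroxyphenyl)tetrahydro-1H,3H-furo[3,4-c]furan-1-one | O=C1O[C@H](c2cc(O)c(O)c(O)c2)[C@H]2CO[C@H](c3ccc(O)c(O)c3)[C@@H]12 | target

**Total step count:** 10
**Longest linear sequence:** 8 steps (1 → 2 → 3 → 4 → 5 → 9 → 12 → 16 → 17)

**Steps most likely to fail**

Step 9 (key cascade). The radical closure may proceed with insufficient control of the C3a/C6a relationship: an adduct whose ester and benzylic arm are trans cannot lactonise and is lost as bromide or alkene. Alternatively, simple reduction of the C–Br bond may outrun cyclisation. The fallback gives the radical carbon a second, temporary ester, so that an ester lies cis to the cation whichever face closes, and makes the radical with an oxidant instead of by photoreduction. It sets out from 9. The lithium enolate 10 is C-acylated with Boc2O (THF, −78 °C) to give the di-tert-butyl malonate F1. Oxidative free-radical cyclisation with Mn(OAc)3·2H2O (2.2 equiv) and Cu(OAc)2 (1 equiv) in AcOH at 50 °C gives the 6a-tert-butoxycarbonyl lactone F2; trivalent manganese generates the malonyl radical and oxidises the benzylic radical, and lactone termination onto aryl alkenes is the usual outcome for malonates. Cleavage of the remaining tert-butyl ester with Me3SiOTf/2,6-lutidine (CH2Cl2, 0 °C, then aqueous work-up) gives the 6a-carboxylic acid F3. Heating in toluene at 110 °C expels CO2, with protonation from the convex face, the only one that keeps the cis ring fusion, and the sequence comes back to the route at 16.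

Step 8 (α-bromination). The ester enolate may expel the cinnamyl alkoxide (E1cB, giving the cinnamate), or NBS may attack the electron-rich styrene. The fallback installs the halogen before the ether oxygen is alkylated and before the styrene is present, without any ester enolate. It sets out from 3. Chlorination with SO2Cl2 (CH2Cl2, 0 °C) gives the α-chloro-β-keto ester F4. Hydrogenation with dynamic kinetic resolution over RuBr2[(R)-BINAP] (H2, CH2Cl2, 50 °C), a transformation established for aryl α-chloro-β-keto esters, should give the anti-chlorohydrin F5 with the benzylic configuration of 4. Acid-catalysed O-allylation with allyl 2,2,2-trichloroacetimidate (cat. TfOH, cyclohexane/CH2Cl2, 0 °C) gives the allyl ether F6; the electron-poor neighbour disfavours benzylic ionisation and no base is present to close an epoxide. Cross-metathesis with 8 under the conditions of step 7 gives the cinnamyl ether F7. Finkelstein exchange (NaI, acetone, 50 °C) gives the α-iodo ester F8 as an epimer mixture at the halogen-bearing carbon. F8 is submitted to the conditions of step 9, where the C–I bond is reduced even more easily, and comes back to the route at 16.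

Step 4 (O-allylation). Alkylation of the hindered benzylic hydroxyl may be slow, with competing retro-aldol cleavage or dehydration to the cinnamate. The fallback makes the ether through a π-allylpalladium electrophile and delivers the whole cinnamyl unit at once. It sets out from 7. Horner–Wadsworth–Emmons olefination (triethyl phosphonoacetate, LiCl, DBU, MeCN, rt) gives the ethyl (E)-cinnamate F9. Reduction with i-Bu2AlH (CH2Cl2, −78 °C) gives the (E)-cinnamyl alcohol F10, and methyl chloroformate/pyridine (CH2Cl2, 0 °C) gives the methyl carbonate F11. Tsuji–Trost etherification of 4, as its zinc alkoxide (Et2Zn, 0.5 equiv), with F11 under Pd(PPh3)4 (5 mol %, zerovalent palladium) in THF at rt attacks the unsubstituted allyl terminus and comes back to the route at 9, so that steps 4, 6 and 7 are not needed.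

**Further compounds**
F1 | step 9 | di-tert-butyl 2-[(S)-[3,4-bis(TBSO)phenyl]{[(2E)-3-[3,4,5-tris(TBSO)phenyl]prop-2-en-1-yl]oxy}methyl]propanedioate | CC(C)(C)OC(=O)C(C(=O)OC(C)(C)C)[C@H](OC/C=C/c1cc(O[Si](C)(C)C(C)(C)C)c(O[Si](C)(C)C(C)(C)C)c(O[Si](C)(C)C(C)(C)C)c1)c1ccc(O[Si](C)(C)C(C)(C)C)c(O[Si](C)(C)C(C)(C)C)c1
F2 | step 9 | 6a-tert-butoxycarbonyl derivative of 16 (ester on the convex face, cis ring fusion, C3, C3a and C6 as in 16) | O=C1O[C@H](c2cc(O[Si](C)(C)C(C)(C)C)c(O[Si](C)(C)C(C)(C)C)c(O[Si](C)(C)C(C)(C)C)c2)[C@H]2CO[C@H](c3ccc(O[Si](C)(C)C(C)(C)C)c(O[Si](C)(C)C(C)(C)C)c3)[C@@]12C(=O)OC(C)(C)C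
F3 | step 9 | 6a-carboxylic acid derived from F2 (same configuration) | O=C1O[C@H](c2cc(O[Si](C)(C)C(C)(C)C)c(O[Si](C)(C)C(C)(C)C)c(O[Si](C)(C)C(C)(C)C)c2)[C@H]2CO[C@H](c3ccc(O[Si](C)(C)C(C)(C)C)c(O[Si](C)(C)C(C)(C)C)c3)[C@@]12C(=O)O
F4 | step 8 | tert-butyl 2-chloro-3-[3,4-bis(TBSO)phenyl]-3-oxopropanoate (racemic) | CC(C)(C)OC(=O)C(Cl)C(=O)c1ccc(O[Si](C)(C)C(C)(C)C)c(O[Si](C)(C)C(C)(C)C)c1
F5 | step 8 | tert-butyl (2R,3R)-2-chloro-3-[3,4-bis(TBSO)phenyl]-3-hydroxypropanoate (anti) | O[C@H](c1ccc(O[Si](C)(C)C(C)(C)C)c(O[Si](C)(C)C(C)(C)C)c1)[C@@H](Cl)C(=O)OC(C)(C)C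
F6 | step 8 | tert-butyl (2R,3R)-3-(allyloxy)-2-chloro-3-[3,4-bis(TBSO)phenyl]propanoate | C=CCO[C@H](c1ccc(O[Si](C)(C)C(C)(C)C)c(O[Si](C)(C)C(C)(C)C)c1)[C@@H](Cl)C(=O)OC(C)(C)C
F7 | step 8 | tert-butyl (2R,3R)-2-chloro-3-[3,4-bis(TBSO)phenyl]-3-{[(2E)-3-[3,4,5-tris(TBSO)phenyl]prop-2-en-1-yl]oxy}propanoate | CC(C)(C)OC(=O)[C@H](Cl)[C@H](OC/C=C/c1cc(O[Si](C)(C)C(C)(C)C)c(O[Si](C)(C)C(C)(C)C)c(O[Si](C)(C)C(C)(C)C)c1)c1ccc(O[Si](C)(C)C(C)(C)C)c(O[Si](C)(C)C(C)(C)C)c1
F8 | step 8 | tert-butyl (2RS,3R)-2-iodo-3-[3,4-bis(TBSO)phenyl]-3-{[(2E)-3-[3,4,5-tris(TBSO)phenyl]prop-2-en-1-yl]oxy}propanoate (epimer mixture at C2) | CC(C)(C)OC(=O)C(I)[C@H](OC/C=C/c1cc(O[Si](C)(C)C(C)(C)C)c(O[Si](C)(C)C(C)(C)C)c(O[Si](C)(C)C(C)(C)C)c1)c1ccc(O[Si](C)(C)C(C)(C)C)c(O[Si](C)(C)C(C)(C)C)c1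
F9 | step 4 | ethyl (2E)-3-[3,4,5-tris(TBSO)phenyl]prop-2-enoate | CCOC(=O)/C=C/c1cc(O[Si](C)(C)C(C)(C)C)c(O[Si](C)(C)C(C)(C)C)c(O[Si](C)(C)C(C)(C)C)c1
F10 | step 4 | (2E)-3-[3,4,5-tris(TBSO)phenyl]prop-2-en-1-ol | OC/C=C/c1cc(O[Si](C)(C)C(C)(C)C)c(O[Si](C)(C)C(C)(C)C)c(O[Si](C)(C)C(C)(C)C)c1
F11 | step 4 | methyl (2E)-3-[3,4,5-tris(TBSO)phenyl]prop-2-en-1-yl carbonate | COC(=O)OC/C=C/c1cc(O[Si](C)(C)C(C)(C)C)c(O[Si](C)(C)C(C)(C)C)c(O[Si](C)(C)C(C)(C)C)c1
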